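**Strategy.** Ring A is built, not alkylated. Its contiguous pattern (acyl at C1, hydroxyl at C2, the lavandulyl CH2 at C3, hydroxyl at C4, hydrogen at C5 and C6) maps onto a 2-lavandulylacetoacetate (C2 to C5) and a terminal ynone (C1 and C6) that already carries the enone and ring B. The bis(trimethylsilyl) dienol ether of the keto ester and this dienynone are joined in one [4+2] benzannulation that forms C1–C2 and C5–C6, closes ring A, expels the ester methoxy group and leaves the side chain between the two phenols. The stereocenter is bought as (R)-lavandulol; ring B carries a fluoride-labile silyl ether, so the finished chalcone never meets strong acid or base.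

Key step: step 9

**Remarks on the chemistry (assumptions)**
- Ring A numbering: C1 bears the enone carbonyl, C2 and C4 the hydroxyls, C3 the side chain.
- The stereocenter is never touched and keeps the spatial arrangement of (R)-lavandulol throughout. Only its CIP descriptor changes, from R to S, once the CH2–O (or CH2–I) carbon is bonded to carbon. The side chain of the target is therefore (2S)-5-methyl-2-(prop-1-en-2-yl)hex-4-en-1-yl.
- Ring B is protected as a tert-butyldimethylsilyl ether and not as an acid-labile acetal. Strong acid on the finished chalcone would invite chroman formation (isopropenyl group and flanking phenols), flavanone closure (ring A C2 hydroxyl) and flavylium formation (ring B ortho hydroxyl). Buffered fluoride avoids all three.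
- (R)-Lavandulol, (triphenylphosphoranylidene)acetaldehyde and ethynylmagnesium bromide (THF solution) are taken as purchased.

**Route**

Step 1
Reactants: 1 (R)-lavandulol [(2R)-5-methyl-2-(prop-1-en-2-yl)hex-4-en-1-ol]
Product: 2 (R)-lavandulyl iodide [(3R)-3-(iodomethyl)-2,6-dimethylhepta-1,5-diene]
Conditions: PPh3, imidazole, I2, CH2Cl2, 0 °C → rt, dark
Reagents that add atoms: iodine, II
Why: Appel iodination is an SN2 displacement at the primary carbon under buffered, acid-free conditions, so the adjacent stereocenter and both alkenes should be unaffected.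

Step 2
Reactants: 2 (R)-lavandulyl iodide; 3 methyl acetoacetate (2 equiv)
Product: 5 methyl 2-[(2S)-5-methyl-2-(prop-1-en-2-yl)hex-4-en-1-yl]-3-oxobutanoate (methyl 2-lavandulylacetoacetate; C2 epimers expected), via sodium enolate of methyl acetoacetate 4 (not isolated)
Conditions: NaH (1.8 equiv), THF, 0 °C; then 2, DMF co-solvent, 60 °C
Reagents that add atoms: none
Why: Acetoacetic ester alkylation, an SN2 C-alkylation by a soft and weakly basic enolate, should outpace elimination at the primary iodide despite its β-branch, excess enolate should suppress dialkylation, and the new α-center is left uncontrolled because the next two steps flatten it.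

Step 3
Reactants: 5 methyl 2-lavandulylacetoacetate
Product: 6 methyl 2-[(2S)-5-methyl-2-(prop-1-en-2-yl)hex-4-en-1-yl]-3-[(trimethylsilyl)oxy]but-2-enoate (E/Z mixture expected)
Conditions: Me3SiCl, Et3N, toluene, rt, 2–3 d; filtration under argon, concentration
Reagents that add atoms: chlorotrimethylsilane, C[Si](C)(C)Cl
Why: Silyl enol ether formation with an amine base traps the ketone enol of the β-keto ester, which removes the acidic α-hydrogen and the C2 stereocenter before the strong-base step.

Step 4
Reactants: 6 silyl enol ether
Product: 8 (1Z)-1-methoxy-2-[(2S)-5-methyl-2-(prop-1-en-2-yl)hex-4-en-1-yl]-1,3-bis[(trimethylsilyl)oxy]buta-1,3-diene (either ketene acetal geometry serves), via lithium dienolate 7 (not isolated)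
Conditions: LiN(iPr)2 (LDA), THF, −78 °C; Me3SiCl, −78 °C → rt; hexane, filtration under argon; used crude
Reagents that add atoms: chlorotrimethylsilane, C[Si](C)(C)Cl
Why: Kinetic γ-deprotonation of the vinylogous ester by the hindered amide gives the extended ester dienolate, whose oxygen is silylated (silyl ketene acetal formation), the standard two-stage entry to 1-alkoxy-1,3-bis(silyloxy)buta-1,3-dienes; no stereocenter is formed.

Step 5
Reactants: 9 salicylaldehyde
Product: 10 2-[(tert-butyldimethylsilyl)oxy]benzaldehyde
Conditions: tBuMe2SiCl, imidazole, CH2Cl2, rt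
Reagents that add atoms: tert-butyldimethylsilyl chloride, CC(C)(C)[Si](C)(C)Cl
Why: Imidazole-promoted silylation of a phenol is routine, and the aryl silyl ether should tolerate the ylide, the Grignard reagent, MnO2 and heat before leaving with fluoride.

Step 6
Reactants: 10 2-[(tert-butyldimethylsilyl)oxy]benzaldehyde; 11 (triphenylphosphoranylidene)acetaldehyde (1.1 equiv)
Product: 12 (E)-3-{2-[(tert-butyldimethylsilyl)oxy]phenyl}prop-2-enal
Conditions: toluene, 80 °C
Reagents that add atoms: none
Why: Wittig olefination with a stabilised formyl ylide is E-selective, and a small excess of ylide at moderate temperature should limit a second homologation of the less electrophilic enal.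

Step 7
Reactants: 12 (E)-3-{2-[(tert-butyldimethylsilyl)oxy]phenyl}prop-2-enal; 13 ethynylmagnesium bromide (1.3 equiv)
Product: 15 (E)-1-{2-[(tert-butyldimethylsilyl)oxy]phenyl}pent-1-en-4-yn-3-ol (racemic at C3), via bromomagnesium alkoxide 14 (not isolated)
Conditions: THF, −78 → 0 °C; sat. aq NH4Cl
Reagents that add atoms: none
Why: Grignard addition of an alkynyl reagent to an enal is 1,2-selective, and the carbinol center is formed as a racemate because the next oxidation erases it.

Step 8
Reactants: 15 enynol
Product: 16 (E)-1-{2-[(tert-butyldimethylsilyl)oxy]phenyl}pent-1-en-4-yn-3-one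
Conditions: activated MnO2 (excess), CH2Cl2, rt; filtration through Celite; used promptly
Reagents that add atoms: none
Why: MnO2 oxidation is selective for the doubly activated (allylic and propargylic) alcohol under neutral heterogeneous conditions that should spare the silyl ether, the terminal alkyne and the E-alkene.

Step 9
Reactants: 8 bis(trimethylsilyl) diene (1.0 equiv); 16 dienynone (1.3 equiv)
Product: 19 (E)-1-{2,4-dihydroxy-3-[(2S)-5-methyl-2-(prop-1-en-2-yl)hex-4-en-1-yl]phenyl}-3-{2-[(tert-butyldimethylsilyl)oxy]phenyl}prop-2-en-1-one (ring B silyl ether of the target), via cyclohexa-1,4-diene cycloadduct 17 (not isolated), via ring A bis(trimethylsilyl) ether 18 (not isolated)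
Conditions: toluene, 0 → 60 °C; concentration; PPTS (cat.), MeOH, rt
Reagents that add atoms: none
Why: The nucleophilic CH2 terminus of diene 8 adds to the unsubstituted β-carbon of ynone 16 and the ketene acetal carbon bonds to the ynone α-carbon, either in one asynchronous Diels–Alder event or as a Mukaiyama–Michael addition whose silyl allenolate closes onto the carboxonium carbon, to give cycloadduct 17. This is the established cycloaromatisation of 1-alkoxy-1,3-bis(silyloxy)buta-1,3-dienes with acetylenic carbonyl compounds to acyl resorcinols, here applied to a new diene and a new ynone. Ring A closes as a six-membered carbocycle in the [4+2] mode (bonds C1–C2 and C5–C6; in the stepwise limit the second bond is a 6-exo-trig Claisen-type attack), after which 1,4-loss of methanol from the mixed ketal carbon aromatises 17 to 18 and acidic methanol solvolyses the two aryl O–SiMe3 bonds while the bulkier aryl O–SitBuMe2 bond should persist. No stereocenter is formed, and the existing one is remote from the reacting atoms and has no acidic hydrogen under these neutral conditions. Regiochemistry is secured by pairing the most nucleophilic diene carbon with the most electrophilic and least hindered alkyne carbon; chemoselectivity by the terminal ynone being a far better acceptor than the β-aryl enone beside it; and the side chain on the central diene carbon both lands between the two oxygens and denies the competing aldol-type [3+3] closure an aromatic outcome.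

Step 10
Reactants: 19 ring B silyl ether of the target
Product: 20 (E)-1-{2,4-dihydroxy-3-[(2S)-5-methyl-2-(prop-1-en-2-yl)hex-4-en-1-yl]phenyl}-3-(2-hydroxyphenyl)prop-2-en-1-one (target)
Conditions: Bu4NF, AcOH (1:1), THF, 0 °C, dark
Reagents that add atoms: none
Why: Fluoride desilylation cleaves the aryl O–Si bond at low temperature, and the acetic acid buffer keeps the freed phenols protonated, so neither base-driven flavanone closure nor acid-driven cyclisation of the lavandulyl or ring B phenol units should start.

**Compound list**

1 | (R)-lavandulol, (2R)-5-methyl-2-(prop-1-en-2-yl)hex-4-en-1-ol | C=C(C)[C@@H](CC=C(C)C)CO | starting material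
2 | (R)-lavandulyl iodide, (3R)-3-(iodomethyl)-2,6-dimethylhepta-1,5-diene | C=C(C)[C@@H](CC=C(C)C)CI | intermediate
3 | methyl acetoacetate | COC(=O)CC(C)=O | starting material
4 | sodium enolate of methyl acetoacetate (not isolated) | COC(=O)C=C(C)[O-].[Na+] | intermediate
5 | methyl 2-[(2S)-5-methyl-2-(prop-1-en-2-yl)hex-4-en-1-yl]-3-oxobutanoate (C2 epimers) | C=C(C)[C@@H](CC=C(C)C)CC(C(C)=O)C(=O)OC | intermediate
6 | methyl 2-[(2S)-5-methyl-2-(prop-1-en-2-yl)hex-4-en-1-yl]-3-[(trimethylsilyl)oxy]but-2-enoate (E/Z mixture) | C=C(C)[C@@H](CC=C(C)C)CC(C(=O)OC)=C(C)O[Si](C)(C)C | intermediate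
7 | lithium dienolate of 6 (not isolated) | C=C(C)[C@@H](CC=C(C)C)CC(C(=C)O[Si](C)(C)C)=C(OC)[O-].[Li+] | intermediate
8 | (1Z)-1-methoxy-2-[(2S)-5-methyl-2-(prop-1-en-2-yl)hex-4-en-1-yl]-1,3-bis[(trimethylsilyl)oxy]buta-1,3-diene | C=C(C)[C@@H](CC=C(C)C)C/C(C(=C)O[Si](C)(C)C)=C(\OC)O[Si](C)(C)C | intermediate
9 | salicylaldehyde | O=Cc1ccccc1O | starting material
10 | 2-[(tert-butyldimethylsilyl)oxy]benzaldehyde | O=Cc1ccccc1O[Si](C)(C)C(C)(C)C | intermediate
11 | (triphenylphosphoranylidene)acetaldehyde | O=CC=P(c1ccccc1)(c1ccccc1)c1ccccc1 | starting material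
12 | (E)-3-{2-[(tert-butyldimethylsilyl)oxy]phenyl}prop-2-enal | O=C/C=C/c1ccccc1O[Si](C)(C)C(C)(C)C | intermediate
13 | ethynylmagnesium bromide | C#C[Mg]Br | starting material
14 | bromomagnesium alkoxide of 15 (not isolated) | C#CC(O[Mg]Br)/C=C/c1ccccc1O[Si](C)(C)C(C)(C)C | intermediate
15 | (E)-1-{2-[(tert-butyldimethylsilyl)oxy]phenyl}pent-1-en-4-yn-3-ol (racemic at C3) | C#CC(O)/C=C/c1ccccc1O[Si](C)(C)C(C)(C)C | intermediate
16 | (E)-1-{2-[(tert-butyldimethylsilyl)oxy]phenyl}pent-1-en-4-yn-3-one | C#CC(=O)/C=C/c1ccccc1O[Si](C)(C)C(C)(C)C | intermediate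
17 | (E)-1-{6-methoxy-5-[(2S)-5-methyl-2-(prop-1-en-2-yl)hex-4-en-1-yl]-4,6-bis[(trimethylsilyl)oxy]cyclohexa-1,4-dien-1-yl}-3-{2-[(tert-butyldimethylsilyl)oxy]phenyl}prop-2-en-1-one (cycloadduct, epimers at the ketal carbon, not isolated) | C=C(C)[C@@H](CC=C(C)C)CC1=C(O[Si](C)(C)C)CC=C(C(=O)/C=C/c2ccccc2O[Si](C)(C)C(C)(C)C)C1(OC)O[Si](C)(C)C | intermediate
18 | (E)-1-{3-[(2S)-5-methyl-2-(prop-1-en-2-yl)hex-4-en-1-yl]-2,4-bis[(trimethylsilyl)oxy]phenyl}-3-{2-[(tert-butyldimethylsilyl)oxy]phenyl}prop-2-en-1-one (not isolated) | C=C(C)[C@@H](CC=C(C)C)Cc1c(O[Si](C)(C)C)ccc(C(=O)/C=C/c2ccccc2O[Si](C)(C)C(C)(C)C)c1O[Si](C)(C)C | intermediate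
19 | (E)-1-{2,4-dihydroxy-3-[(2S)-5-methyl-2-(prop-1-en-2-yl)hex-4-en-1-yl]phenyl}-3-{2-[(tert-butyldimethylsilyl)oxy]phenyl}prop-2-en-1-one | C=C(C)[C@@H](CC=C(C)C)Cc1c(O)ccc(C(=O)/C=C/c2ccccc2O[Si](C)(C)C(C)(C)C)c1O | intermediate
20 | (E)-1-{2,4-dihydroxy-3-[(2S)-5-methyl-2-(prop-1-en-2-yl)hex-4-en-1-yl]phenyl}-3-(2-hydroxyphenyl)prop-2-en-1-one | C=C(C)[C@@H](CC=C(C)C)Cc1c(O)ccc(C(=O)/C=C/c2ccccc2O)c1O | target

**Step count and risks**

Total steps: 10. Longest linear sequence: 6 steps (steps 1, 2, 3, 4, 9, 10; the ring B branch through steps 5, 6, 7, 8, 9, 10 is equally long).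

Steps most likely to fail:

1. Step 9 (benzannulation). The cross-conjugated dienynone may oligomerise or take the diene at its styryl enone, or the first C–C bond may form without the ring closing. The fallback sets out from diene 8 and assembles the enone after ring A instead of carrying it through the ring formation. The same benzannulation protocol (toluene, 0 → 60 °C; PPTS, MeOH) with the simpler, commercial but-3-yn-2-one should give 1-{2,4-dihydroxy-3-[(2S)-5-methyl-2-(prop-1-en-2-yl)hex-4-en-1-yl]phenyl}ethan-1-one F1. A Claisen–Schmidt condensation of the polyanion of F1 with aldehyde 10 (LiN(SiMe3)2, 4 equiv, THF, −78 °C → rt, mild acidic work-up) then builds the enone. This non-nucleophilic base variant is known for unprotected 2-hydroxyacetophenones and should leave the aryl silyl ether in place. The fallback comes back to the route at 19.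

2. Step 2 (alkylation). Substitution at the β-branched carbon by the ambident, weakly nucleophilic acetoacetate anion may be sluggish, so that O-alkylation and dialkylation erode the C-alkylated product. The fallback sets out from iodide 2 and separates C–C bond formation from introduction of the acetyl group. Malonic ester alkylation (NaCH(CO2Me)2 from dimethyl malonate and NaH, THF/DMF, 60 °C) should give dimethyl 2-[(2S)-5-methyl-2-(prop-1-en-2-yl)hex-4-en-1-yl]propanedioate F2. Krapcho demethoxycarbonylation (LiCl, wet DMSO, 150 °C) should give methyl (4R)-7-methyl-4-(prop-1-en-2-yl)oct-6-enoate F3, whose descriptor changes by priority only. Claisen-type C-acetylation of its lithium enolate (LiN(iPr)2, 2.1 equiv, THF, −78 °C; acetyl chloride) comes back to the route at 5.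

3. Step 6 (formyl olefination). The enal product may be homologated a second time by the ylide, or unreacted hindered aldehyde may persist and be hard to separate. The fallback sets out from aldehyde 10. A Horner–Wadsworth–Emmons reaction with diethyl [2-(methoxy(methyl)amino)-2-oxoethyl]phosphonate (LiCl, DBU, MeCN, rt) should give (E)-3-{2-[(tert-butyldimethylsilyl)oxy]phenyl}-N-methoxy-N-methylprop-2-enamide F4, which cannot over-react. Addition of ethynylmagnesium bromide 13 (THF, −78 → 0 °C) follows, with inverse quench into cold aqueous NaHSO4 so that the released N,O-dimethylhydroxylamine is protonated before it can add to the ynone. This bypasses 12 and 15 and comes back to the route at 16.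

**Further compounds**

F1 | step 9 | 1-{2,4-dihydroxy-3-[(2S)-5-methyl-2-(prop-1-en-2-yl)hex-4-en-1-yl]phenyl}ethan-1-one | C=C(C)[C@@H](CC=C(C)C)Cc1c(O)ccc(C(C)=O)c1O
F2 | step 2 | dimethyl 2-[(2S)-5-methyl-2-(prop-1-en-2-yl)hex-4-en-1-yl]propanedioate | C=C(C)[C@@H](CC=C(C)C)CC(C(=O)OC)C(=O)OC
F3 | step 2 | methyl (4R)-7-methyl-4-(prop-1-en-2-yl)oct-6-enoate | C=C(C)[C@@H](CC=C(C)C)CCC(=O)OC
F4 | step 6 | (E)-3-{2-[(tert-butyldimethylsilyl)oxy]phenyl}-N-methoxy-N-methylprop-2-enamide | CON(C)C(=O)/C=C/c1ccccc1O[Si](C)(C)C(C)(C)C
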